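The flavonol is disconnected at O1–C2 and at the C3–O bond, which leads back to a diaryl ynone. The key step exploits two features. One is the tetrasubstituted C2=C3 alkene of ring C (O1 and ring B on C2, oxygen and C4 on C3), which is an alkyne after anti addition of oxygen and an electrophile. The other is the C5–OH···O=C4 hydrogen bond bridging rings A and C. In one operation ICl closes ring C, forms O1–C2 and places iodine on C3 as the handle for the hydroxyl group. The precursor is a 6-hydroxy-2,3,4-trimethoxyphenyl ynone: the future C5–OH is free and chelated, and the future O1 is a methyl ether that leaves as chloromethane.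

Key step: step 6

Remark on the chemistry: the target has no stereocentre and no stable stereoaxis, so it is achiral and there is no enantiomer to select. The one stereocentre that appears on the way (the propargylic carbinol of step 4) is made racemic and is erased by the oxidation that follows.

Step 1
Reactants: 1 2-hydroxy-4-methoxybenzaldehyde
Product: 2 2-(benzyloxy)-4-methoxybenzaldehyde
Conditions: BnBr, K2CO3, DMF, 60 °C
Reagents that add atoms: benzyl bromide, BrCc1ccccc1
Why: Williamson ether synthesis, in which the chelated phenol is the only acidic site of 1 and is O-benzylated by SN2 in warm DMF, the benzyl ether being chosen because it should survive organolithium, MnO2, ICl and Grignard reagents and leave by hydrogenolysis at the very end.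

Step 2
Reactants: 2 2-(benzyloxy)-4-methoxybenzaldehyde
Product: 3 2-(benzyloxy)-1-ethynyl-4-methoxybenzene
Conditions: dimethyl (1-diazo-2-oxopropyl)phosphonate, K2CO3, MeOH, 0 °C → rt
Reagents that add atoms: dimethyl (1-diazo-2-oxopropyl)phosphonate, CC(=O)C(=[N+]=[N-])P(=O)(OC)OC
Why: Seyferth–Gilbert homologation in the Ohira–Bestmann variant, in which methanolysis of the reagent releases the diazomethylphosphonate anion, this olefinates the non-enolisable aldehyde, and loss of N2 with a 1,2-hydride shift gives the terminal alkyne under conditions that leave both aryl ethers untouched.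

Step 3
Reactants: 4 3,4,5-trimethoxyphenol
Product: 6 6-hydroxy-2,3,4-trimethoxybenzaldehyde, via aryl iminium chloride 5 (not isolated)
Conditions: POCl3, DMF, 0 °C → rt; then H2O, 0 °C → rt
Reagents that add atoms: N,N-dimethylformamide, CN(C)C=O (formyl carbon); water, O (carbonyl oxygen)
Why: Vilsmeier–Haack formylation, in which the para position of 4 is blocked by a methoxy group and the two free ortho positions are equivalent by symmetry, so only one aldehyde can form and the old phenol oxygen is singled out from the start as the future C5–OH.

Step 4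
Reactants: 3 2-(benzyloxy)-1-ethynyl-4-methoxybenzene; 6 6-hydroxy-2,3,4-trimethoxybenzaldehyde
Product: 9 2-{3-[2-(benzyloxy)-4-methoxyphenyl]-1-hydroxyprop-2-yn-1-yl}-3,4,5-trimethoxyphenol (racemic), via lithium acetylide 7 (not isolated), via lithium phenoxide 8 (not isolated)
Conditions: 3 (2.3 equiv), n-BuLi (2.2 equiv), THF, −78 °C; then 6, −78 → 0 °C; aq NH4Cl; crude into step 5
Reagents that add atoms: none
Why: 1,2-addition of a lithium acetylide to an aldehyde, in which the first equivalent of 7 turns the phenol into its lithium salt 8 (this salt is the only protection needed), the second adds to the non-enolisable formyl group, the liberated 3 is recovered, and the carbinol centre is left racemic because step 5 erases it.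

Step 5
Reactants: 9 2-{3-[2-(benzyloxy)-4-methoxyphenyl]-1-hydroxyprop-2-yn-1-yl}-3,4,5-trimethoxyphenol
Product: 10 3-[2-(benzyloxy)-4-methoxyphenyl]-1-(6-hydroxy-2,3,4-trimethoxyphenyl)prop-2-yn-1-one
Conditions: activated MnO2 (excess), CH2Cl2, rt
Reagents that add atoms: none
Why: manganese dioxide oxidation of a benzylic and propargylic alcohol, in which the doubly activated carbinol should react first in a neutral medium, so that acid-induced ionisation to an o-quinone methide is avoided and the ynone is stabilised by its phenol–carbonyl hydrogen bond.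

Step 6
Reactants: 10 3-[2-(benzyloxy)-4-methoxyphenyl]-1-(6-hydroxy-2,3,4-trimethoxyphenyl)prop-2-yn-1-one
Product: 12 2'-(benzyloxy)-5-hydroxy-3-iodo-7,8,4'-trimethoxyflavone, via methyloxonium chloride 11 (not isolated)
Conditions: ICl (1.05 equiv), CH2Cl2, −78 °C, dark; aq Na2S2O3
Reagents that add atoms: iodine monochloride, ClI
Why: ICl delivers I+ to the alkyne carbon next to the carbonyl (future C3) while positive charge develops on the carbon bearing ring B (future C2), the oxygen of the ring A methoxy group that is ortho to the acyl group and flanked by a second methoxy group attacks that carbon anti to iodine to give methyloxonium chloride 11, and chloride removes the methyl group by SN2 as chloromethane, which makes the closure irreversible and keeps the medium neutral. The closest known reaction type is the ICl-induced demethylative cyclisation of o-methoxyaryl alkynyl ketones to 3-iodochromones and 3-iodoflavones. Ring C closes in the 6-endo-dig mode and no stereocentre is formed, the anti addition being stored only as the trans relation of O1 and iodine across C2=C3. The first selectivity needed is the choice between the two oxygens ortho to the acyl group: in base-free CH2Cl2 the free phenol is locked in a resonance-assisted hydrogen bond to the carbonyl oxygen, which turns the alkyne towards the methoxy oxygen, so the phenol could reach C2 only after giving up this bond and rotating about the aryl–carbonyl axis, whereas the out-of-plane and therefore more σ-donating methoxy oxygen is already in place, and this should give the 5-hydroxy-7,8-dimethoxy pattern and not the 5,6,7-trimethoxy one. The second is 6-endo over 5-exo closure, secured by the polarisation of the ynone and by the 2',4'-dialkoxyaryl group, which put the cationic character on C2, and the same polarisation makes a 5-endo attack of the 2'-benzyloxy oxygen on C3 (benzofuran formation) electronically mismatched. The third is alkyne over arene iodination, secured by one equivalent of ICl at −78 °C, by the intramolecular trap and by the acyl group and the chelate, which lower the reactivity of ring A.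

Step 7
Reactants: 12 2'-(benzyloxy)-5-hydroxy-3-iodo-7,8,4'-trimethoxyflavone
Product: 15 2'-(benzyloxy)-3,5-dihydroxy-7,8,4'-trimethoxyflavone, via C3 Grignard species 13 (not isolated), via C3 dimethyl boronate 14 (not isolated)
Conditions: iPrMgCl·LiCl (2.2 equiv), THF, −40 °C; B(OMe)3, −40 °C → rt; then AcOH, 30% aq H2O2, 0 °C → rt
Reagents that add atoms: hydrogen peroxide, OO
Why: iodine–magnesium exchange with the LiCl-activated Grignard reagent, borate trapping and peroxide oxidation (C–B to C–O migration with retention at C3), in which the first equivalent only deprotonates the C5–OH, whose magnesium chelate with C4=O shields the vinylogous ester carbonyl, the second should exchange the electron-poor α-iodo-β-oxy-enone iodide faster than it adds, the sequence C3-metalated flavone, borate, peroxide is an established entry to flavonols, and flavonols tolerate peroxide as the Algar–Flynn–Oyamada reaction shows, so that C3 acts as the nucleophile and no alkoxide or hydroxide meets the base-sensitive 3-iodopyranone.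

Step 8
Reactants: 15 2'-(benzyloxy)-3,5-dihydroxy-7,8,4'-trimethoxyflavone
Product: 16 3,5,2'-trihydroxy-7,8,4'-trimethoxyflavone
Conditions: H2 (1 atm), 10% Pd/C, EtOAc–MeOH, rt
Reagents that add atoms: none
Why: catalytic hydrogenolysis of an aryl benzyl ether, in which the benzylic C–O bond is the only bond of 15 expected to be cleaved at one atmosphere (C2=C3 is part of the conjugated 3-hydroxypyranone), and because no methyl ether has to be removed no Lewis acid is needed and the methoxy groups at C7, C8 and C4' are not at risk.

Compound list
1 | 2-hydroxy-4-methoxybenzaldehyde | COc1ccc(C=O)c(O)c1 | starting material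
2 | 2-(benzyloxy)-4-methoxybenzaldehyde | COc1ccc(C=O)c(OCc2ccccc2)c1 | intermediate
3 | 2-(benzyloxy)-1-ethynyl-4-methoxybenzene | COc1ccc(C#C)c(OCc2ccccc2)c1 | intermediate
4 | 3,4,5-trimethoxyphenol | COc1cc(O)cc(OC)c1OC | starting material
5 | N-[(6-hydroxy-2,3,4-trimethoxyphenyl)methylidene]-N-methylmethanaminium chloride | C[N+](C)=Cc1c(O)cc(OC)c(OC)c1OC.[Cl-] | intermediate
6 | 6-hydroxy-2,3,4-trimethoxybenzaldehyde | O=Cc1c(O)cc(OC)c(OC)c1OC | intermediate
7 | {[2-(benzyloxy)-4-methoxyphenyl]ethynyl}lithium | COc1ccc(C#C[Li])c(OCc2ccccc2)c1 | intermediate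
8 | lithium 2-formyl-3,4,5-trimethoxyphenolate | [Li]Oc1cc(OC)c(OC)c(OC)c1C=O | intermediate
9 | 2-{3-[2-(benzyloxy)-4-methoxyphenyl]-1-hydroxyprop-2-yn-1-yl}-3,4,5-trimethoxyphenol, racemic | COc1ccc(C#CC(O)c2c(O)cc(OC)c(OC)c2OC)c(OCc2ccccc2)c1 | intermediate
10 | 3-[2-(benzyloxy)-4-methoxyphenyl]-1-(6-hydroxy-2,3,4-trimethoxyphenyl)prop-2-yn-1-one | COc1ccc(C#CC(=O)c2c(O)cc(OC)c(OC)c2OC)c(OCc2ccccc2)c1 | intermediate
11 | 2-[2-(benzyloxy)-4-methoxyphenyl]-5-hydroxy-3-iodo-7,8-dimethoxy-1-methyl-4-oxo-4H-chromen-1-ium chloride | COc1ccc(C2=C(I)C(=O)c3c(O)cc(OC)c(OC)c3[O+]2C)c(OCc2ccccc2)c1.[Cl-] | intermediate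
12 | 2'-(benzyloxy)-5-hydroxy-3-iodo-7,8,4'-trimethoxyflavone | COc1ccc(-c2oc3c(OC)c(OC)cc(O)c3c(=O)c2I)c(OCc2ccccc2)c1 | intermediate
13 | 3-(chloromagnesio)flavone derived from 12, as its chloromagnesium 5-phenoxide | COc1ccc(-c2oc3c(OC)c(OC)cc(O[Mg]Cl)c3c(=O)c2[Mg]Cl)c(OCc2ccccc2)c1 | intermediate
14 | dimethyl flavon-3-ylboronate derived from 13, as its chloromagnesium 5-phenoxide | COc1ccc(-c2oc3c(OC)c(OC)cc(O[Mg]Cl)c3c(=O)c2B(OC)OC)c(OCc2ccccc2)c1 | intermediate
15 | 2'-(benzyloxy)-3,5-dihydroxy-7,8,4'-trimethoxyflavone | COc1ccc(-c2oc3c(OC)c(OC)cc(O)c3c(=O)c2O)c(OCc2ccccc2)c1 | intermediate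
16 | 3,5,2'-trihydroxy-7,8,4'-trimethoxyflavone (achiral) | COc1ccc(-c2oc3c(OC)c(OC)cc(O)c3c(=O)c2O)c(O)c1 | target

Total step count: 8. Longest linear sequence: 7 (steps 1, 2, 4, 5, 6, 7, 8).

Steps most likely to fail

**Step 6.** The hydrogen bond may not hold the conformation firmly enough, so that closure runs through the phenolic oxygen. Iodination of ring A ortho to the free phenol, or of ring B para to the benzyloxy group, may outrun attack on the alkyne. Iodine and chloride may also simply add across the triple bond.
- The fallback replaces conformational control by a blocking group. It sets out from 10 and comes back at 12.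
- The phenol is capped with Ac2O and Et3N in CH2Cl2 at 0 °C, without a nucleophilic catalyst, to give 2-{3-[2-(benzyloxy)-4-methoxyphenyl]prop-2-ynoyl}-3,4,5-trimethoxyphenyl acetate F1.
- In F1 the ester oxygen is no longer a competent nucleophile and ring A is deactivated, so ICl in CH2Cl2 at −78 °C can close the ring only through the methoxy oxygen. This should give 5-acetoxy-2'-(benzyloxy)-3-iodo-7,8,4'-trimethoxyflavone F2.
- Brief methanolysis of F2 (K2CO3, MeOH, 0 °C) returns to 12.

**Step 7.** The C3–magnesium species may be lost by protonation before the borate reaches it. It may open ring C by anti β-elimination of the O1 aryloxide, or the Grignard reagent may add to the pyranone.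
- The fallback makes the C–B bond by palladium catalysis, so that no carbanion is generated at C3. It sets out from 12 and comes back at 15.
- Miyaura borylation (B2pin2, PdCl2(dppf), KOAc, dioxane, 80 °C) should give 2'-(benzyloxy)-5-hydroxy-7,8,4'-trimethoxyflavon-3-ylboronic acid pinacol ester F3.
- F3 is oxidised without purification with NaBO3·4H2O in THF–H2O at rt to 15.

**Step 4.** Addition to the aldehyde may be sluggish, because the phenoxide and three methoxy groups deactivate it. The very electron-rich carbinol may also ionise towards an o-quinone methide during work-up or on standing.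
- The fallback reverses the polarity and sets the ketone oxidation level directly, so that no carbinol is formed. It sets out from 3 (as its acetylide 7) and from 4 and comes back at 10.
- Acetylide 7 is carbamoylated with N-methoxy-N-methylcarbamoyl chloride in THF at −78 °C to give 3-[2-(benzyloxy)-4-methoxyphenyl]-N-methoxy-N-methylprop-2-ynamide F4.
- Phenol 4 is converted with MOMCl and iPr2NEt in CH2Cl2 into 1,2,3-trimethoxy-5-(methoxymethoxy)benzene F5.
- n-BuLi in THF at 0 °C lithiates F5 at one of its two equivalent positions between the OMOM and OMe groups (directed ortho-metalation), giving [2,3,4-trimethoxy-6-(methoxymethoxy)phenyl]lithium F6.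
- F6 is acylated by F4 at −78 °C with a cold acidic quench, so that the released amine cannot add to the ynone. This should give 3-[2-(benzyloxy)-4-methoxyphenyl]-1-[2,3,4-trimethoxy-6-(methoxymethoxy)phenyl]prop-2-yn-1-one F7.
- NaHSO4 on silica in CH2Cl2 at rt removes the carbonyl-flanked phenolic MOM group of F7 and returns to 10.

Further compounds
F1 | step 6 | 2-{3-[2-(benzyloxy)-4-methoxyphenyl]prop-2-ynoyl}-3,4,5-trimethoxyphenyl acetate | COc1ccc(C#CC(=O)c2c(OC(C)=O)cc(OC)c(OC)c2OC)c(OCc2ccccc2)c1
F2 | step 6 | 5-acetoxy-2'-(benzyloxy)-3-iodo-7,8,4'-trimethoxyflavone | COc1ccc(-c2oc3c(OC)c(OC)cc(OC(C)=O)c3c(=O)c2I)c(OCc2ccccc2)c1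
F3 | step 7 | 2'-(benzyloxy)-5-hydroxy-7,8,4'-trimethoxyflavon-3-ylboronic acid pinacol ester | COc1ccc(-c2oc3c(OC)c(OC)cc(O)c3c(=O)c2B4OC(C)(C)C(C)(C)O4)c(OCc2ccccc2)c1
F4 | step 4 | 3-[2-(benzyloxy)-4-methoxyphenyl]-N-methoxy-N-methylprop-2-ynamide | COc1ccc(C#CC(=O)N(C)OC)c(OCc2ccccc2)c1
F5 | step 4 | 1,2,3-trimethoxy-5-(methoxymethoxy)benzene | COCOc1cc(OC)c(OC)c(OC)c1
F6 | step 4 | [2,3,4-trimethoxy-6-(methoxymethoxy)phenyl]lithium | COCOc1cc(OC)c(OC)c(OC)c1[Li]
F7 | step 4 | 3-[2-(benzyloxy)-4-methoxyphenyl]-1-[2,3,4-trimethoxy-6-(methoxymethoxy)phenyl]prop-2-yn-1-one | COCOc1cc(OC)c(OC)c(OC)c1C(=O)C#Cc1ccc(OC)cc1OCc1ccccc1
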